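**Plan**

1. Retrosynthesis: the ring B quinone is traced to a hydroquinone held as benzyl ethers (as is the C6 phenol of ring A), and the C4 methylene to a temporary C4–OEt ether. The pyran ring (ring C) is then cut at C2–C3 and C4–C4a in one stroke, leaving an aryloxymethyl pivalate (ring A with O1 and C2) and an E β-aryl enol ether (ring B with C3 and C4).
2. The enol ether is cut at the aryl–C3 bond (Suzuki–Miyaura coupling) and the pivalate at O1–C2 (phenoxide alkylation). Both arenes come from 2,3-dimethoxyhydroquinone, made in two steps from 2,3-dimethoxyphenol through the symmetric quinone and divided between a double and a single benzylation.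
3. Forward: rings A and B are made from that one diol, C3=C4 is joined to ring B and C2 to O1 of ring A. Ring C closes in the key step, the ethoxy group is then cut out, and debenzylation with oxidation of ring B finishes the synthesis.
4. Enabling feature: with C2 at the formaldehyde level, C2–O1–C8a–C4a of ring C is an aryl oxocarbenium ion, a cationic 2-oxadiene. Its carbon terminus C4a is the only free position ortho to O1 and lies para to the C7 methoxy group of ring A. C4 is a plain benzylic CH2, so it can carry a temporary ethoxy group that makes the C3=C4 partner an enol ether, reverses the polarity of the vinylarene and so places ring B on C3.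
5. Stereochemistry: the single stereocenter C3 (S) comes from face selection on the enol ether by a chiral counteranion in the key step; the second center formed there (C4) is temporary and is removed in step 9.

Key step: step 8

Assumption: the sense of induction of the chiral acid in step 8 has to be found by experiment; the catalyst antipode that leads to the (3S) series is meant throughout, and both antipodes are equally accessible.

Step 1
Reactants: 1 2,3-dimethoxyphenol
Product: 2 2,3-dimethoxy-1,4-benzoquinone
Conditions: K2[ON(SO3)2] (2.2 equiv), KH2PO4, H2O–acetone, 0 °C to rt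
Reagents that add atoms: Fremy's salt (dipotassium nitrosodisulfonate), [K+].[K+].[O]N(S(=O)(=O)[O-])S(=O)(=O)[O-]
Why: Oxidation of a phenol with a free para position by Fremy's salt (Teuber reaction) runs through the phenoxyl radical and para attack of a second nitrosodisulfonate radical, a reaction type established for 2,3-dialkoxyphenols.

Step 2
Reactants: 2 2,3-dimethoxy-1,4-benzoquinone
Product: 3 2,3-dimethoxybenzene-1,4-diol (2,3-dimethoxyhydroquinone)
Conditions: Na2S2O4 (aq), EtOAc, rt; organic layer dried and concentrated under Ar, the diol kept under Ar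
Reagents that add atoms: none
Why: Two-electron reduction of a benzoquinone to its hydroquinone by dithionite is standard and quantitative in a two-phase medium, and the diol is isolated once so that it can be divided between steps 3 and 4.

Step 3
Reactants: 3 2,3-dimethoxybenzene-1,4-diol
Product: 4 1,4-bis(benzyloxy)-2,3-dimethoxybenzene
Conditions: BnBr (2.5 equiv), K2CO3, DMF, 60 °C, under Ar
Reagents that add atoms: benzyl bromide, BrCc1ccccc1
Why: Williamson benzylation of both phenoxides of the symmetric hydroquinone with excess benzyl bromide is standard, the inert atmosphere keeping the diol from re-oxidation.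

Step 4
Reactants: 3 2,3-dimethoxybenzene-1,4-diol
Product: 5 4-(benzyloxy)-2,3-dimethoxyphenol
Conditions: BnBr (1.0 equiv), K2CO3, acetone, reflux, under Ar; extraction into aqueous NaOH, acidification, chromatography
Reagents that add atoms: benzyl bromide, BrCc1ccccc1
Why: Williamson etherification with one equivalent of benzyl bromide on the symmetric diol can give only one mono-ether; the neutral bis-ether 4 formed beside it stays in the organic phase on base extraction and is fed into step 5, and the far more polar diol is removed by chromatography and recycled.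

Step 5
Reactants: 4 1,4-bis(benzyloxy)-2,3-dimethoxybenzene
Product: 6 1,4-bis(benzyloxy)-5-bromo-2,3-dimethoxybenzene
Conditions: NBS (1.05 equiv), MeCN, 0 °C to rt
Reagents that add atoms: N-bromosuccinimide, O=C1CCC(=O)N1Br
Why: Electrophilic aromatic bromination of the tetra-alkoxyarene, whose two free ring positions are equivalent and whose first bromine deactivates the ring, should give a single monobromide.

Step 6
Reactants: 6 1,4-bis(benzyloxy)-5-bromo-2,3-dimethoxybenzene; 7 (E)-2-(2-ethoxyethenyl)-4,4,5,5-tetramethyl-1,3,2-dioxaborolane
Product: 8 1,4-bis(benzyloxy)-5-[(E)-2-ethoxyethenyl]-2,3-dimethoxybenzene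
Conditions: Pd(OAc)2, SPhos, K3PO4, 1,4-dioxane–H2O, 80 °C; chromatography on Et3N-treated silica
Reagents that add atoms: none
Why: Suzuki–Miyaura coupling of an electron-rich, ortho-substituted aryl bromide with an alkenyl boronate under SPhos-ligated zerovalent palladium proceeds with retention of alkene geometry, so the E enol ether is obtained and survives the basic medium.

Step 7
Reactants: 5 4-(benzyloxy)-2,3-dimethoxyphenol; 9 chloromethyl pivalate
Product: 10 [4-(benzyloxy)-2,3-dimethoxyphenoxy]methyl pivalate
Conditions: K2CO3, NaI (cat.), DMF, rt
Reagents that add atoms: none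
Why: O-alkylation of the phenoxide by chloromethyl pivalate under iodide (Finkelstein) catalysis is the standard route to aryl pivaloyloxymethyl ethers, the hindered ester carbonyl disfavouring acyl transfer.

Step 8
Reactants: 10 [4-(benzyloxy)-2,3-dimethoxyphenoxy]methyl pivalate; 8 1,4-bis(benzyloxy)-5-[(E)-2-ethoxyethenyl]-2,3-dimethoxybenzene
Product: 13 (3S,4R)-6-(benzyloxy)-3-[2,5-bis(benzyloxy)-3,4-dimethoxyphenyl]-4-ethoxy-7,8-dimethoxychromane (3,4-trans), via aryloxymethyl oxocarbenium ion 11 (not isolated), via open-chain ethoxycarbenium ion 12 (not isolated)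
Conditions: (S,S)-IDPi (confined N-triflyl imidodiphosphorimidate Brønsted acid from 3,3'-diaryl-BINOL, 5 mol%), 5 Å MS, CH2Cl2, −40 °C, 8 (1.3 equiv) added slowly
Reagents that add atoms: none
Why: Proposed new method: a catalytic enantioselective oxa-Povarov reaction of a formaldehyde-level aryl oxocarbenium ion with a β-aryl enol ether; the strong confined acid protonates the pivalate of 10 and expels pivalic acid to give the cationic 2-oxadiene 11 (C2=O1–C8a=C4a) as a contact ion pair with its chiral anion, the enol ether 8 adds through its aryl-bearing carbon to C2 to give the ethoxycarbenium ion 12, and C4a attacks C4 with return of the proton to the anion, which turns the catalyst over. The closest known reaction types are the Lewis acid mediated oxa-Povarov reaction of aryl oxocarbenium ions with alkenes, the chiral acid catalysed Povarov reaction of enol ethers and enecarbamates, and the confined-acid catalysed asymmetric Prins reaction of formaldehyde-derived oxocarbenium ions with aryl alkenes. Ring C closes by a 6-exo-trig Friedel–Crafts alkylation in which the arene bond C8a=C4a is the endocyclic nucleophile, so the whole is a stepwise polar [4+2] annulation. C3 is set in the first C–C bond formation by the chiral counteranion, which should let only one face of the E enol ether reach C2; C4 is set in the closure by the substrate, expected trans to the C3 aryl group (E geometry, both groups pseudo-equatorial), and is erased in step 9, so both C4 epimers serve. The step needs regioselectivity for bonding C2 to the aryl-bearing carbon (the bare vinylarene would put the aryl group on C4), which the temporary ethoxy group on the other alkene carbon secures by making C3 the nucleophilic and C4 the cationic site, and it needs closure at C4a, which is the only free position ortho to O1 and is para to the C7 methoxy group. It also needs the enol ether to outrun the alkoxyarenes as the nucleophile, which its higher nucleophilicity and the slow addition of 8 at low temperature are meant to secure.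

Step 9
Reactants: 13 (3S,4R)-6-(benzyloxy)-3-[2,5-bis(benzyloxy)-3,4-dimethoxyphenyl]-4-ethoxy-7,8-dimethoxychromane
Product: 15 (3S)-6-(benzyloxy)-3-[2,5-bis(benzyloxy)-3,4-dimethoxyphenyl]-7,8-dimethoxychromane, via C4 benzylic cation 14 (not isolated)
Conditions: Et3SiH (5 equiv), TMSOTf (0.2 equiv), CH2Cl2, −78 to −40 °C
Reagents that add atoms: none
Why: Silyl triflate catalysed ionic hydrogenation of an activated benzylic ether, in which the C4 cation 14 (stabilised by O1 and the C7 methoxy group) should take hydride from excess Et3SiH at low temperature faster than it loses H3, so the C3 configuration is kept and the benzyl ethers are untouched.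

Step 10
Reactants: 15 (3S)-6-(benzyloxy)-3-[2,5-bis(benzyloxy)-3,4-dimethoxyphenyl]-7,8-dimethoxychromane
Product: 17 5-[(3S)-6-hydroxy-7,8-dimethoxy-3,4-dihydro-2H-chromen-3-yl]-2,3-dimethoxycyclohexa-2,5-diene-1,4-dione (CNP0302517.1), via hydroquinone triol 16 (not isolated)
Conditions: H2 (1 atm), Pd/C, EtOAc–MeOH, rt; filtration under Ar; then Ag2O, MgSO4, Et2O, rt
Reagents that add atoms: none
Why: Hydrogenolysis of the three aryl benzyl ethers over Pd/C gives triol 16, in which only ring B is a free hydroquinone, so the mild two-electron oxidant Ag2O should convert it to the quinone while the para-alkoxyphenol of ring A and the C3 stereocenter are not touched.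

**Compound list**

1 | 2,3-dimethoxyphenol | COc1cccc(O)c1OC | starting material
2 | 2,3-dimethoxy-1,4-benzoquinone | COC1=C(OC)C(=O)C=CC1=O | intermediate
3 | 2,3-dimethoxybenzene-1,4-diol (2,3-dimethoxyhydroquinone) | COc1c(O)ccc(O)c1OC | intermediate
4 | 1,4-bis(benzyloxy)-2,3-dimethoxybenzene | COc1c(OCc2ccccc2)ccc(OCc2ccccc2)c1OC | intermediate
5 | 4-(benzyloxy)-2,3-dimethoxyphenol | COc1c(O)ccc(OCc2ccccc2)c1OC | intermediate
6 | 1,4-bis(benzyloxy)-5-bromo-2,3-dimethoxybenzene | COc1c(OCc2ccccc2)cc(Br)c(OCc2ccccc2)c1OC | intermediate
7 | (E)-2-(2-ethoxyethenyl)-4,4,5,5-tetramethyl-1,3,2-dioxaborolane | CCO/C=C/B1OC(C)(C)C(C)(C)O1 | starting material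
8 | 1,4-bis(benzyloxy)-5-[(E)-2-ethoxyethenyl]-2,3-dimethoxybenzene | CCO/C=C/c1cc(OCc2ccccc2)c(OC)c(OC)c1OCc1ccccc1 | intermediate
9 | chloromethyl pivalate (chloromethyl 2,2-dimethylpropanoate) | CC(C)(C)C(=O)OCCl | starting material
10 | [4-(benzyloxy)-2,3-dimethoxyphenoxy]methyl pivalate | COc1c(OCOC(=O)C(C)(C)C)ccc(OCc2ccccc2)c1OC | intermediate
11 | [4-(benzyloxy)-2,3-dimethoxyphenyl](methylidene)oxonium, the aryloxymethyl oxocarbenium ion (ion pair with the catalyst anion) | C=[O+]c1ccc(OCc2ccccc2)c(OC)c1OC | intermediate
12 | ethyl{(2S)-2-[2,5-bis(benzyloxy)-3,4-dimethoxyphenyl]-3-[4-(benzyloxy)-2,3-dimethoxyphenoxy]propylidene}oxonium, the open-chain ethoxycarbenium ion | COc1c(OC)c(OCc2ccccc2)cc([C@H](C=[O+]CC)COc2ccc(OCc3ccccc3)c(OC)c2OC)c1OCc1ccccc1 | intermediate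
13 | (3S,4R)-6-(benzyloxy)-3-[2,5-bis(benzyloxy)-3,4-dimethoxyphenyl]-4-ethoxy-7,8-dimethoxychromane (3,4-trans) | COc1c(OC)c(OCc2ccccc2)cc([C@H]2COc3c(OC)c(OC)c(OCc4ccccc4)cc3[C@@H]2OCC)c1OCc1ccccc1 | intermediate
14 | (3S)-6-(benzyloxy)-3-[2,5-bis(benzyloxy)-3,4-dimethoxyphenyl]-7,8-dimethoxychroman-4-ylium, the C4 benzylic cation | COc1c(OC)c(OCc2ccccc2)cc([C@H]2COc3c(OC)c(OC)c(OCc4ccccc4)cc3[CH+]2)c1OCc1ccccc1 | intermediate
15 | (3S)-6-(benzyloxy)-3-[2,5-bis(benzyloxy)-3,4-dimethoxyphenyl]-7,8-dimethoxychromane | COc1c(OC)c(OCc2ccccc2)cc([C@H]2COc3c(OC)c(OC)c(OCc4ccccc4)cc3C2)c1OCc1ccccc1 | intermediate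
16 | (3S)-3-(2,5-dihydroxy-3,4-dimethoxyphenyl)-7,8-dimethoxychroman-6-ol | COc1c(OC)c(O)cc([C@H]2COc3c(OC)c(OC)c(O)cc3C2)c1O | intermediate
17 | 5-[(3S)-6-hydroxy-7,8-dimethoxy-3,4-dihydro-2H-chromen-3-yl]-2,3-dimethoxycyclohexa-2,5-diene-1,4-dione (CNP0302517.1) | COC1=C(OC)C(=O)C([C@H]2COc3c(cc(O)c(OC)c3OC)C2)=CC1=O | target

**Totals and risks**

Total steps: 10. Longest linear sequence: 8 steps (steps 1, 2, 3, 5, 6, 8, 9, 10).

Step 8 is the most likely to fail. The C2–C3 bond formation may show poor facial selectivity. The C3 center may also be lost by proton loss from cation 12 before ring closure or by acid-induced loss of ethanol from 13, and the enol ether may be consumed by protonation and self-condensation. The fallback sets the stereocenter after the annulation by known chemistry. It sets out from 8 and 10, which are combined without chiral control (Tf2NH, 10 mol%, 5 Å MS, CH2Cl2, −78 °C) to give the racemic trans-4-ethoxychroman F1. Warming with catalytic p-TsOH in toluene eliminates ethanol to give the achiral 3-aryl-2H-chromene F2. Asymmetric hydrogenation of this trisubstituted cyclic alkene follows, with [Ir(cod)(tBu-PHOX)][B(C6H3(CF3)2)4] (a chiral phosphine–oxazoline complex of monovalent iridium, ligand antipode chosen for the (3S) product), H2 (50 bar), CH2Cl2, rt. This reaction type is established for 3-aryl-2H-chromenes, and the fallback comes back to the route at 15.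

Step 9 is the second risk. Proton loss from the C4 cation to the conjugated chromene, followed by re-protonation, would erode the C3 configuration. The fallback sets out from 13 and cleaves the C4–OEt bond and the three benzyl ethers together by surface hydrogenolysis (H2, Pd(OH)2/C, EtOAc–AcOH, rt), which does not pass through a free C4 cation. It comes back to the route at triol 16, which is oxidised with Ag2O as in step 10; it makes no compound outside the list (entry F0).

Step 7 is the third risk. The phenoxide may attack the ester carbonyl of chloromethyl pivalate (acyl transfer) in place of the CH2–Cl carbon. The fallback builds the O,O-acetal in two stages through an O,S-acetal. It sets out from 5, which is alkylated with chloromethyl methyl sulfide (NaH, NaI, DMF) to give the methylthiomethyl ether F3. Chlorinolysis of the C–S bond (SO2Cl2, CH2Cl2, −78 °C) gives the chloromethyl ether F4, and displacement with CsO2CCMe3 in DMF comes back to the route at 10.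

**Further compounds**

F1 | step 8 | racemic 3,4-trans-6-(benzyloxy)-3-[2,5-bis(benzyloxy)-3,4-dimethoxyphenyl]-4-ethoxy-7,8-dimethoxychromane (drawn without configuration) | COc1c(OC)c(OCc2ccccc2)cc(C2COc3c(OC)c(OC)c(OCc4ccccc4)cc3C2OCC)c1OCc1ccccc1
F2 | step 8 | 6-(benzyloxy)-3-[2,5-bis(benzyloxy)-3,4-dimethoxyphenyl]-7,8-dimethoxy-2H-chromene | COc1c(OC)c(OCc2ccccc2)cc(C2=Cc3cc(OCc4ccccc4)c(OC)c(OC)c3OC2)c1OCc1ccccc1
F0 | step 9 | none | none
F3 | step 7 | 1-(benzyloxy)-2,3-dimethoxy-4-[(methylsulfanyl)methoxy]benzene | COc1c(OCSC)ccc(OCc2ccccc2)c1OC
F4 | step 7 | 1-(benzyloxy)-4-(chloromethoxy)-2,3-dimethoxybenzene | COc1c(OCCl)ccc(OCc2ccccc2)c1OC
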